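**Retrosynthetic overview** (side chain numbered C1 = OCH2 to C8; coumarin numbered as usual)

1. Target 10 is a (2E,4R)-4-acetoxy-3,7-dimethylocta-2,6-dienyl ether of 4-hydroxy-5-methylcoumarin. The chain is cut at C3–C4 (alkenyl carbon to acetoxy carbinol carbon), and the same operation also makes C2–H and C4–OAc.
2. Enabling feature: C4 is an allylic carbinol on the trisubstituted C2=C3 alkene, with C2–H cis to C4 and only a methyl group on C3. This is the imprint of syn-hydrometalation of a but-2-ynyl ether followed by 1,2-addition to an aldehyde, so alkyne 4, hydride, aldehyde 6 and Ac2O are joined in one flask.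
3. Alkyne 4 comes from 4-hydroxy-5-methylcoumarin 2 and but-2-yn-1-ol 3 (O4–C1 bond, Mitsunobu). Aldehyde 6 comes from 4-methylpent-3-en-1-ol 5 by oxidation.
4. Ring formation: only the pyranone ring (O1–C2–C3–C4–C4a–C8a) is built, in step 1, on the benzene ring of ketone 1. No ring is formed afterwards.

Key step: step 4

Assumption: the (R)-amino thiol ligand is taken to direct alkenyl transfer to the Si face of the aldehyde; should the sense prove opposite, the (S)-ligand is used with no other change.

**Step 1**
Reactants: 1 1-(2-hydroxy-6-methylphenyl)ethan-1-one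
Product: 2 4-hydroxy-5-methyl-2H-chromen-2-one
Conditions: (EtO)2CO, NaH (3.5 equiv), toluene, 110 °C; then aq. HCl
Reagents that add atoms: diethyl carbonate, CCOC(=O)OCC
Why: Claisen-type C-acylation of the methyl ketone enolate by diethyl carbonate, followed by lactonisation onto the ortho phenoxide, is the standard 4-hydroxycoumarin synthesis and should close the pyranone ring with the methyl group at C5.

**Step 2**
Reactants: 2 4-hydroxy-5-methyl-2H-chromen-2-one; 3 but-2-yn-1-ol
Product: 4 4-(but-2-yn-1-yloxy)-5-methyl-2H-chromen-2-one
Conditions: PPh3, DIAD, THF, 0 °C to rt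
Reagents that add atoms: none
Why: Mitsunobu etherification, in which the acidic enol of 2 (pKa about 4) should displace the alkoxyphosphonium of the primary propargylic alcohol through O4 at room temperature, avoiding the C3-alkylation seen with propargylic halides and staying far below any propargyl Claisen rearrangement.

**Step 3**
Reactants: 5 4-methylpent-3-en-1-ol
Product: 6 4-methylpent-3-enal
Conditions: Dess–Martin periodinane, CH2Cl2, 0 °C to rt; pentane, filtration; used at once as a cold solution
Reagents that add atoms: none
Why: Dess–Martin oxidation is near-neutral and non-aqueous, so the aldehyde should form without over-oxidation and without migration of the β,γ-double bond into conjugation, provided the volatile product is kept cold and in solution.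

**Step 4**
Reactants: 4 4-(but-2-yn-1-yloxy)-5-methyl-2H-chromen-2-one; 6 4-methylpent-3-enal
Product: 10 (2E,4R)-3,7-dimethyl-1-[(5-methyl-2-oxo-2H-chromen-4-yl)oxy]octa-2,6-dien-4-yl acetate, via alkenylzirconocene chloride 7 (not isolated), via alkenyl(methyl)zinc 8 (not isolated), via methylzinc alkoxide 9 (not isolated)
Conditions: Cp2Zr(H)Cl (1.05 equiv), CH2Cl2, rt; solvent switch to toluene; Me2Zn (1.1 equiv), −65 °C; (R)-2-[1-(dimethylamino)ethyl]benzenethiol (10 mol%), then 6 (1.3 equiv), −30 °C; Ac2O (3 equiv), DMAP (5 mol%), −30 °C to rt; cold 1 M HCl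
Reagents that add atoms: acetic anhydride, CC(=O)OC(C)=O
Why: syn-Hydrozirconation of the but-2-ynyl ether delivers H to C2 and Zr to C3 (the alkyne carbon carrying the small methyl group, not the CH2O-coumarin arm), which fixes the (E)-geometry; Me2Zn then exchanges Zr for Zn with retention, the amino thiolate–zinc chelate activates aldehyde 6 and transfers the alkenyl group (in preference to methyl) to its carbonyl carbon, and the zinc alkoxide is acetylated in the same flask. The closest known reaction type is the hydrozirconation/Zr-to-Zn transmetalation/ligand-catalysed asymmetric alkenylation of aldehydes, finished by the ordinary acylation of a zinc alkoxide with an anhydride. No ring is closed. The new stereocentre C4 is set under catalyst control: alkenyl delivery to the Si face of the aldehyde (O > CH2 > H) gives 4R, because the alkenyl carbon outranks the C5 methylene in the CIP order. The step needs regioselectivity (Zr at C3, not C2), chemoselectivity (alkyne before the lactone carbonyl, alkenyl before methyl transfer) and enantioselectivity against the zirconocene-promoted background addition. These should be secured by the methyl/CH2OAr size difference (a C2-zirconated isomer would in any case be lost by β-elimination of the coumarin-4-olate and not carried forward), by the low electrophilicity of the 4-alkoxycoumarin carbonyl (a vinylogous carbonate) towards one equivalent of Cp2Zr(H)Cl, and by ligand acceleration at −30 °C.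

**Compound list** (Cp rings are drawn σ-bonded in SMILES)

1 | 1-(2-hydroxy-6-methylphenyl)ethan-1-one | CC(=O)c1c(C)cccc1O | starting material
2 | 4-hydroxy-5-methyl-2H-chromen-2-one | Cc1cccc2oc(=O)cc(O)c12 | intermediate
3 | but-2-yn-1-ol | CC#CCO | starting material
4 | 4-(but-2-yn-1-yloxy)-5-methyl-2H-chromen-2-one | CC#CCOc1cc(=O)oc2cccc(C)c12 | intermediate
5 | 4-methylpent-3-en-1-ol | CC(C)=CCCO | starting material
6 | 4-methylpent-3-enal | CC(C)=CCC=O | intermediate
7 | chlorobis(cyclopentadienyl)[(2E)-4-[(5-methyl-2-oxo-2H-chromen-4-yl)oxy]but-2-en-2-yl]zirconium | Cl[Zr](C1C=CC=C1)(C1C=CC=C1)/C(C)=C/COc1cc(=O)oc2cccc(C)c12 | intermediate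
8 | methyl[(2E)-4-[(5-methyl-2-oxo-2H-chromen-4-yl)oxy]but-2-en-2-yl]zinc | C[Zn]/C(C)=C/COc1cc(=O)oc2cccc(C)c12 | intermediate
9 | methylzinc (2E,4R)-3,7-dimethyl-1-[(5-methyl-2-oxo-2H-chromen-4-yl)oxy]octa-2,6-dien-4-olate | C[Zn]O[C@H](CC=C(C)C)/C(C)=C/COc1cc(=O)oc2cccc(C)c12 | intermediate
10 | (2E,4R)-3,7-dimethyl-1-[(5-methyl-2-oxo-2H-chromen-4-yl)oxy]octa-2,6-dien-4-yl acetate | CC(=O)O[C@H](CC=C(C)C)/C(C)=C/COc1cc(=O)oc2cccc(C)c12 | target

**Step count:** 4 steps in total. Longest linear sequence: 3 steps (1 → 2 → 4 → 10).

**Steps most likely to fail**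

Step 4. Three processes could defeat the one-flask coupling:
- Hydride could be delivered to the lactone carbonyl instead of the alkyne.
- Zirconium could go to C2, after which the coumarin-4-olate is expelled by β-elimination.
- The zirconocene-promoted background addition could erode the enantioselectivity with this unbranched, enolisable aldehyde.

The fallback sets out from alcohol 3 and coumarin 2 and comes back at target 10. Alcohol 3 is hydrozirconated away from the coumarin (Cp2ZrCl2/DIBAL-H as in situ Cp2Zr(H)Cl, THF, then I2) to (2E)-3-iodobut-2-en-1-ol F1. Mitsunobu coupling of F1 with 2 (PPh3, DIAD, THF) should give the vinyl iodide 4-{[(2E)-3-iodobut-2-en-1-yl]oxy}-5-methyl-2H-chromen-2-one F2, which can be purified free of regioisomers. A catalytic asymmetric Nozaki–Hiyama–Kishi coupling of F2 with aldehyde 6 (CrCl2 10 mol%, chiral sulfonamide–oxazoline ligand of the enantiomer giving 4R, NiCl2·dmp cat., Mn, Cp2ZrCl2, LiCl, MeCN, rt) forms the same C3–C4 bond under neutral conditions. It should give the allylic alcohol 4-{[(2E,4R)-4-hydroxy-3,7-dimethylocta-2,6-dien-1-yl]oxy}-5-methyl-2H-chromen-2-one F3. Acetylation of F3 (Ac2O, pyridine, DMAP, CH2Cl2, 0 °C) then gives 10.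

Step 3. The β,γ-double bond of the aldehyde may migrate into conjugation by enolisation, and the volatile aldehyde may be lost or self-condense during concentration and storage. The fallback sets out from alcohol 5 and comes back at aldehyde 6. Alcohol 5 is oxidised in a buffered two-phase TEMPO/NaOCl system (KBr, NaHCO3, CH2Cl2/H2O, 0 °C), and the organic layer is shaken at once with aqueous NaHSO3. The aldehyde is thus never concentrated but captured as the solid, storable bisulfite adduct sodium 1-hydroxy-4-methylpent-3-ene-1-sulfonate F4. Aldehyde 6 is released from F4 just before step 4 by exchange with aqueous formaldehyde under a pentane layer at 0 °C (neutral pH), and the dried pentane/toluene solution is used directly.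

Step 2. The ambident coumarin anion may be alkylated at the ring-carbonyl oxygen (giving the 2-alkoxychromone isomer), and the peri 5-methyl group shields O4 and slows the wanted pathway. The fallback sets out from coumarin 2 and comes back at alkyne 4 by reversing the polarity. Compound 2 is converted with POCl3 (reflux) into 4-chloro-5-methyl-2H-chromen-2-one F5. The chloride of F5 is then displaced at C4 by the sodium alkoxide of 3 (NaH, THF, 0 °C) in an addition–elimination that can only give the 4-ether 4.

**Further compounds**

F1 | step 4 | (2E)-3-iodobut-2-en-1-ol | C/C(I)=C\CO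
F2 | step 4 | 4-{[(2E)-3-iodobut-2-en-1-yl]oxy}-5-methyl-2H-chromen-2-one | C/C(I)=C\COc1cc(=O)oc2cccc(C)c12
F3 | step 4 | 4-{[(2E,4R)-4-hydroxy-3,7-dimethylocta-2,6-dien-1-yl]oxy}-5-methyl-2H-chromen-2-one | O[C@H](CC=C(C)C)/C(C)=C/COc1cc(=O)oc2cccc(C)c12
F4 | step 3 | sodium 1-hydroxy-4-methylpent-3-ene-1-sulfonate | CC(C)=CCC(O)S(=O)(=O)[O-].[Na+]
F5 | step 2 | 4-chloro-5-methyl-2H-chromen-2-one | Cc1cccc2oc(=O)cc(Cl)c12
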